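**Plan**

1. Retrosynthesis: both tertiary C–O bonds (pyran O–CMe2 and bridging O–C(Me)) are cut to an all-trans 1,3-bis(quinolonyl)cyclohexene. The C–C bond to one quinolone is then cut (allylic Friedel–Crafts) to a 5,6-trans-3-methylcyclohex-2-enone, which is contracted to a 2-isopropenylcyclobutanone, itself cut into isopropenylketene and an (E)-3-alkenylquinolone.
2. Forward: quinolone → 3-iodide → Heck alkene → [2+2] cyclobutanone → ring expansion (four to six) → Luche reduction → second quinolone at the allylic carbon → bridging ether, then the dimethylpyran last.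
3. Enabling feature: in the carbocycle, the CH that carries the pyran-fused quinolone is a cation-stabilised site (the quinolone 4-oxygen donates through C4=C3) and lies CH–CH2–C away from the methyl-bearing ether carbon. The CH carrying the other quinolone can be read as a former carbonyl, so the ring is a 3-methylcyclohex-2-enone with the donor at C5, the γ-recombination product of a 3-donor-2-isopropenylcyclobutanone.
4. Relative configuration: E-alkene plus suprafacial [2+2] and a reversible ring expansion give the trans CH–CH pair; the second quinolone enters anti to the CMe2O group; the ether carbon is fixed by the bridge.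
5. Absolute configuration: it can only be set in the last step, because the tertiary cation that precedes both ether closures is mirror-symmetric; a chiral acid chooses which quinolone oxygen bridges.

Key step: step 5

Assumption: the sense of induction of the chiral acid in step 8 cannot be predicted; the antipode that gives 14 is chosen by trial.
Remark: 8, 10, 11 and 12 are racemates; their SMILES show the enantiomer that maps atom for atom onto 14.

**Step 1**
Reactants: 1 4-hydroxy-1-methylquinolin-2(1H)-one
Product: 2 4-hydroxy-3-iodo-1-methylquinolin-2(1H)-one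
Conditions: NIS, MeCN, 0 °C to rt
Reagents that add atoms: N-iodosuccinimide, O=C1CCC(=O)N1I
Why: Electrophilic iodination (enol halogenation) at C3, the only nucleophilic ring carbon of the vinylogous acid, so no selectivity issue arises.

**Step 2**
Reactants: 2 4-hydroxy-3-iodo-1-methylquinolin-2(1H)-one; 3 2-methylbut-3-en-2-ol
Product: 4 (E)-4-hydroxy-3-(3-hydroxy-3-methylbut-1-en-1-yl)-1-methylquinolin-2(1H)-one
Conditions: Pd(OAc)2 (5 mol%), P(o-tol)3, Et3N, DMF, 80 °C
Reagents that add atoms: none
Why: Mizoroki–Heck reaction: the quinolonyl–palladium species adds to the terminal alkene carbon and β-hydride elimination can only take the hydrogen next to the ring (the carbinol carbon has none), which should give the conjugated E-alkene.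

**Step 3**
Reactants: 4 (E)-4-hydroxy-3-(3-hydroxy-3-methylbut-1-en-1-yl)-1-methylquinolin-2(1H)-one
Product: 5 (E)-1-methyl-4-(triethylsilyloxy)-3-[3-methyl-3-(triethylsilyloxy)but-1-en-1-yl]quinolin-2(1H)-one
Conditions: TESOTf (2.4 equiv), 2,6-lutidine, CH2Cl2, −78 to 0 °C
Reagents that add atoms: triethylsilyl trifluoromethanesulfonate, CC[Si](CC)(CC)OS(=O)(=O)C(F)(F)F
Why: Silyl triflate with a hindered pyridine base silylates the acidic enol and the tertiary alcohol alike, which masks both against acylation by the ketene in step 4 while keeping the 4-oxygen an electron donor.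

**Step 4**
Reactants: 5 (E)-1-methyl-4-(triethylsilyloxy)-3-[3-methyl-3-(triethylsilyloxy)but-1-en-1-yl]quinolin-2(1H)-one; 6 3-methylbut-2-enoyl chloride
Product: 8 racemic 3,4-trans-2-(prop-1-en-2-yl)-3-[1-methyl-2-oxo-4-(triethylsilyloxy)-1,2-dihydroquinolin-3-yl]-4-[2-(triethylsilyloxy)propan-2-yl]cyclobutan-1-one (both C2 epimers), via isopropenylketene 7 (not isolated)
Conditions: 6 (slow addition), Et3N, PhMe, 90 °C
Reagents that add atoms: none
Why: Ketene–alkene [2+2] cycloaddition (Staudinger-type ketene cycloaddition): Et3N converts 6 by 1,4-dehydrochlorination into vinylketene 7, whose carbonyl carbon should bond to the alkene carbon remote from the quinolone (the nucleophilic end of the O–C4=C3–CH=CH donor system) and whose α-carbon to the quinolone-bearing carbon, suprafacially on the alkene, so that the E-geometry becomes the 3,4-trans relationship; the configuration at C2 is of no consequence.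

**Step 5**
Reactants: 8 racemic 3,4-trans-2-isopropenyl-3-quinolonyl-4-(silyloxypropyl)cyclobutanone
Product: 10 racemic 5,6-trans-3-methyl-5-[1-methyl-2-oxo-4-(triethylsilyloxy)-1,2-dihydroquinolin-3-yl]-6-[2-(triethylsilyloxy)propan-2-yl]cyclohex-2-en-1-one, via ring-opened oxocarbenium dienolate 9 (not isolated)
Conditions: Sc(OTf)3 (10 mol%), CH2Cl2, −40 to 0 °C
Reagents that add atoms: none
Why: Proposed new method: Sc(OTf)3 on the ketone oxygen makes the bond between C3 (bearing the 4-silyloxyquinolonyl donor, whose oxygen pushes through C4=C3 of the quinolone) and C2 (an α-carbon, bearing isopropenyl) a donor–acceptor bond; it should break heterolytically to the O-silyl oxocarbenium ion/scandium dienolate 9, and the γ-carbon of the dienolate (the former isopropenyl CH2) should add back to the cationic carbon, a net 1,3-shift that expands the four-membered ring by two carbons. The closest known reaction types are the Lewis-acid ring opening of 3-alkoxy- and 3-arylcyclobutanones to 1,4-zwitterions (used in formal [4+2] reactions), the vinylogous Mukaiyama–Michael addition and the thermal or alkoxide-accelerated vinylcyclobutane-to-cyclohexene rearrangement. The six-membered ring closes in the 6-(enolendo)-exo-trig mode onto the exocyclic C=C of the oxocarbenium ion. Of the two stereocentres of 10, C6 is the untouched C4 of 8, and C5 is formed under control of C6 through a half-chair transition state with both large groups pseudo-equatorial; because 10 is still a vinylogous donor–acceptor system the closure is reversible through 9, so the trans isomer should accumulate and both C2 epimers of 8 converge on one product. The step needs cleavage toward C2 and not toward C4 (the other α-carbon), and γ- over α-reclosure: the first is secured by the isopropenyl group, which makes the departing enolate a conjugated dienolate, the second by strain, since α-attack only regenerates 8 whereas γ-attack gives the strain-free conjugated enone.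

**Step 6**
Reactants: 10 racemic 5,6-trans-3-methyl-5-quinolonyl-6-(silyloxypropyl)cyclohex-2-en-1-one
Product: 11 racemic 4-hydroxy-3-{(1,6-trans,5,6-cis)-5-hydroxy-3-methyl-6-[2-(triethylsilyloxy)propan-2-yl]cyclohex-3-en-1-yl}-1-methylquinolin-2(1H)-one
Conditions: NaBH4, CeCl3·7H2O, MeOH, −40 °C; then K2CO3 (cat.), MeOH, 0 °C
Reagents that add atoms: none
Why: Luche reduction: the cerium-modified borohydride should add 1,2 to the enone from the face away from the bulky C6 substituent, and the labile 4-O-silyl group is then methanolysed while the tertiary silyl ether stays; the carbinol configuration is lost again in step 7.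

**Step 7**
Reactants: 11 racemic allylic alcohol; 1 4-hydroxy-1-methylquinolin-2(1H)-one
Product: 12 racemic all-trans 3,3'-{5-methyl-2-[2-(triethylsilyloxy)propan-2-yl]cyclohex-4-ene-1,3-diyl}bis(4-hydroxy-1-methylquinolin-2(1H)-one)
Conditions: 1 (2 equiv), (PhO)2P(O)OH (10 mol%), HFIP/CH2Cl2, 0 °C to rt
Reagents that add atoms: none
Why: Acid-mediated allylic substitution (SN1, Friedel–Crafts-type C-alkylation of a 1,3-dicarbonyl): the allyl cation from 11 should be taken by the nucleophilic C3 of 1 at its secondary terminus and anti to the neighbouring C(Me)2OSiEt3 group, as in the terpenylation of resorcinols with p-menthadienols, which sets the all-trans arrangement; the weak acid should leave the trisubstituted alkene and the tertiary silyl ether untouched.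

**Step 8**
Reactants: 12 racemic all-trans bis(quinolonyl)cyclohexene
Product: 14 paraensidimerin C, via bridged monoether 13 (not isolated)
Conditions: IDPi (confined chiral imidodiphosphorimidate Brønsted acid, 5 mol%, used as whichever enantiomer delivers 14), 4 Å MS, CHCl3, 40 °C
Reagents that add atoms: none
Why: Proposed new method: protonation of the trisubstituted alkene of either enantiomer of 12 gives the same tertiary cation, which has a mirror plane through the C(Me) cation carbon, the opposite CH and its CMe2 carbon, so the racemate is funnelled into one achiral ion; within the ion pair with the confined chiral anion one of the two enantiotopic quinolone oxygens should capture the cation (bridged ether 13, carbocycle in a boat), after which loss of Et3SiOH from the tertiary silyl ether lets the remaining quinolone oxygen close the trans-fused dimethylpyran; the closest known reaction types are the imidodiphosphorimidate-catalysed asymmetric intramolecular hydroalkoxylation of unactivated alkenes and chiral-acid desymmetrisations of meso diols.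

**Compound list**

1 | 4-hydroxy-1-methylquinolin-2(1H)-one | Cn1c(=O)cc(O)c2ccccc21 | starting material
2 | 4-hydroxy-3-iodo-1-methylquinolin-2(1H)-one | Cn1c(=O)c(I)c(O)c2ccccc21 | intermediate
3 | 2-methylbut-3-en-2-ol | C=CC(C)(C)O | starting material
4 | (E)-4-hydroxy-3-(3-hydroxy-3-methylbut-1-en-1-yl)-1-methylquinolin-2(1H)-one | Cn1c(=O)c(/C=C/C(C)(C)O)c(O)c2ccccc21 | intermediate
5 | (E)-1-methyl-4-(triethylsilyloxy)-3-[3-methyl-3-(triethylsilyloxy)but-1-en-1-yl]quinolin-2(1H)-one | Cn1c(=O)c(/C=C/C(C)(C)O[Si](CC)(CC)CC)c(O[Si](CC)(CC)CC)c2ccccc21 | intermediate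
6 | 3-methylbut-2-enoyl chloride | CC(C)=CC(Cl)=O | starting material
7 | isopropenylketene (3-methylbuta-1,3-dien-1-one) | C=C(C)C=C=O | intermediate
8 | racemic 3,4-trans-2-(prop-1-en-2-yl)-3-[1-methyl-2-oxo-4-(triethylsilyloxy)-1,2-dihydroquinolin-3-yl]-4-[2-(triethylsilyloxy)propan-2-yl]cyclobutan-1-one, C2 epimers | O=C1C(C(C)=C)[C@H](c2c(O[Si](CC)(CC)CC)c3ccccc3n(C)c2=O)[C@H]1C(C)(C)O[Si](CC)(CC)CC | intermediate
9 | ring-opened O-silyl oxocarbenium dienolate (zwitterion from cleavage of the C2–C3 bond of 8) | [O-]C(=CC(C)=C)[C@H](C(C)(C)O[Si](CC)(CC)CC)C=C1C(=O)N(C)c2ccccc2C1=[O+][Si](CC)(CC)CC | intermediate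
10 | racemic 5,6-trans-3-methyl-5-[1-methyl-2-oxo-4-(triethylsilyloxy)-1,2-dihydroquinolin-3-yl]-6-[2-(triethylsilyloxy)propan-2-yl]cyclohex-2-en-1-one | O=C1C=C(C)C[C@H](c2c(O[Si](CC)(CC)CC)c3ccccc3n(C)c2=O)[C@H]1C(C)(C)O[Si](CC)(CC)CC | intermediate
11 | racemic 4-hydroxy-3-{(1,6-trans,5,6-cis)-5-hydroxy-3-methyl-6-[2-(triethylsilyloxy)propan-2-yl]cyclohex-3-en-1-yl}-1-methylquinolin-2(1H)-one | O[C@H]1C=C(C)C[C@H](c2c(O)c3ccccc3n(C)c2=O)[C@H]1C(C)(C)O[Si](CC)(CC)CC | intermediate
12 | racemic all-trans 3,3'-{5-methyl-2-[2-(triethylsilyloxy)propan-2-yl]cyclohex-4-ene-1,3-diyl}bis(4-hydroxy-1-methylquinolin-2(1H)-one) | CC1=C[C@@H](c2c(O)c3ccccc3n(C)c2=O)[C@H](C(C)(C)O[Si](CC)(CC)CC)[C@@H](c2c(O)c3ccccc3n(C)c2=O)C1 | intermediate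
13 | bridged monoether: the 2-oxabicyclo[3.3.1]nonene ring of 14 closed, the other quinolone with free 4-OH, the tertiary silyl ether intact | CC[Si](CC)(CC)OC(C)(C)[C@@H]1[C@@H](c2c(O)c3ccccc3n(C)c2=O)C[C@]2(C)C[C@H]1c1c(c3ccccc3n(C)c1=O)O2 | intermediate
14 | paraensidimerin C | Cn1c(=O)c2c(c3ccccc31)OC(C)(C)[C@@H]1[C@@H]2C[C@]2(C)C[C@H]1c1c(c3ccccc3n(C)c1=O)O2 | target

Total step count: 8. Longest linear sequence: 8 steps (from 1).

**Steps most likely to fail**

Step 5 (Proposed new method). The heterolysis may run toward the other α-carbon, the oxocarbenium ion may lose a proton instead of being recaptured (ring-opened enones), or the tertiary silyl ether may ionise under the Lewis acid. Fallback, from 8 back to 10, by the known alkoxide-accelerated rearrangement of 2-vinylcyclobutanols: NaBH4 (MeOH, 0 °C) reduces 8 to the cyclobutanol F1. Its potassium alkoxide (KH, 18-crown-6, THF, 0 °C to rt) should undergo the [1,3]-shift, the carbinol carbon migrating to the isopropenyl terminus, to give the cyclohex-3-enol F2. Dess–Martin periodinane oxidises F2 to the β,γ-enone F3, and Et3N brings the double bond into conjugation, which arrives at 10. The two CH stereocentres are not touched in this sequence.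

Step 8 (Proposed new method). The catalyst may discriminate poorly between the two enantiotopic quinolone oxygens; the pyran may close at the silyl ether carbon before the alkene is protonated, which commits the racemate before the symmetric cation is reached; and re-ionisation of the product ethers would erode the enantiomeric purity. Fallback, from 12 to 14: TfOH (5 mol%) in HFIP/CH2Cl2 at 0 °C closes both rings without induction and should give 14 together with its mirror image F4; preparative HPLC on amylose tris(3,5-dimethylphenylcarbamate) then separates 14.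

Step 4. The cycloaddition may be too slow at the hindered trans-alkene, so that the vinylketene oligomerises, and the 4-O-silyl group may be lost. Fallback, from 5 to 8: dichloroketene F5 (from Cl3CCOCl and Zn/Cu, Et2O) is far more electrophilic and should add with the same orientation to give the 2,2-dichlorocyclobutanone F6. Bu3SnH/AIBN (PhH, 80 °C) removes both chlorines to give the cyclobutanone F7. Palladium-catalysed α-alkenylation of its enolate with 2-bromopropene (Pd2(dba)3, a biaryl phosphine, LiN(SiMe3)2, PhMe), which should occur at the CH2 α-carbon and not at the hindered CH, then gives 8.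

**Further compounds**

F1 | step 5 | 3,4-trans-2-(prop-1-en-2-yl)-3-[1-methyl-2-oxo-4-(triethylsilyloxy)-1,2-dihydroquinolin-3-yl]-4-[2-(triethylsilyloxy)propan-2-yl]cyclobutan-1-ol | OC1C(C(C)=C)[C@H](c2c(O[Si](CC)(CC)CC)c3ccccc3n(C)c2=O)[C@H]1C(C)(C)O[Si](CC)(CC)CC
F2 | step 5 | 5,6-trans-3-methyl-5-[1-methyl-2-oxo-4-(triethylsilyloxy)-1,2-dihydroquinolin-3-yl]-6-[2-(triethylsilyloxy)propan-2-yl]cyclohex-3-en-1-ol | OC1CC(C)=C[C@H](c2c(O[Si](CC)(CC)CC)c3ccccc3n(C)c2=O)[C@H]1C(C)(C)O[Si](CC)(CC)CC
F3 | step 5 | 5,6-trans-3-methyl-5-[1-methyl-2-oxo-4-(triethylsilyloxy)-1,2-dihydroquinolin-3-yl]-6-[2-(triethylsilyloxy)propan-2-yl]cyclohex-3-en-1-one | O=C1CC(C)=C[C@H](c2c(O[Si](CC)(CC)CC)c3ccccc3n(C)c2=O)[C@H]1C(C)(C)O[Si](CC)(CC)CC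
F4 | step 8 | mirror image of paraensidimerin C | Cn1c(=O)c2c(c3ccccc31)OC(C)(C)[C@H]1[C@H]2C[C@@]2(C)C[C@@H]1c1c(c3ccccc3n(C)c1=O)O2
F5 | step 4 | dichloroketene | ClC(Cl)=C=O
F6 | step 4 | 3,4-trans-2,2-dichloro-3-[1-methyl-2-oxo-4-(triethylsilyloxy)-1,2-dihydroquinolin-3-yl]-4-[2-(triethylsilyloxy)propan-2-yl]cyclobutan-1-one | O=C1C(Cl)(Cl)[C@H](c2c(O[Si](CC)(CC)CC)c3ccccc3n(C)c2=O)[C@H]1C(C)(C)O[Si](CC)(CC)CC
F7 | step 4 | 3,4-trans-3-[1-methyl-2-oxo-4-(triethylsilyloxy)-1,2-dihydroquinolin-3-yl]-4-[2-(triethylsilyloxy)propan-2-yl]cyclobutan-1-one | O=C1C[C@H](c2c(O[Si](CC)(CC)CC)c3ccccc3n(C)c2=O)[C@H]1C(C)(C)O[Si](CC)(CC)CC
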